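**Retrosynthetic overview**
1. The pyranone ring closes last. Removing all MOM groups from ketone 18 unmasks a 2,4-dihydroxybenzylic alcohol. This ionises to an o-quinone methide or benzylic cation that the 8a-OH traps, so C2 is reset trans to C3 under thermodynamic control.
2. Ketone 18 comes from the aryllithium of the lavandulyl-bearing arene 8 (ortho-metalation) and Weinreb amide 17. The amide carries C3 from (R)-solketal and the B-ring from ArLi addition.
3. Arene 8 comes from arylzinc of 2 plus the redox-active ester of (R)-limononic acid, followed by MeMgBr. The acid comes from (R)-limonene, whose ring is opened by ozone ([3+2] cycloaddition/cycloreversion), so the isopropenyl stereocentre ends up on an acyclic chain.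
4. Order of ring events: limonene ring opened first, both arenes already formed, pyranone ring closed last.

Assumption: (R)-limonene and (R)-solketal are cheap commercial materials. The two C2 epimers of 13 are carried on as a mixture, because C2 is erased and reset at the final cyclisation.

---

**Step 1**
Reactants: 1 (5-methoxybenzene-1,3-diol)
Product: 2 (1,3-bis(methoxymethoxy)-5-methoxybenzene)
Conditions: MOMCl (2.4 equiv), i-Pr2NEt, CH2Cl2, 0 °C → rt
Reagents that add atoms: MOMCl, ClCOC
Why: Williamson-type O-alkylation gives a symmetric arene whose C2 (between the two MOM groups) and C4/C6 are each a single, equivalent site for directed ortho-metalation.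

**Step 2**
Reactants: 3 ((R)-(+)-limonene)
Product: 4 ((3R)-6-oxo-3-(prop-1-en-2-yl)heptanal)
Conditions: O3 (1.0 equiv), CH2Cl2/MeOH, –78 °C; then Me2S, –78 °C → rt
Reagents that add atoms: ozone, [O-][O+]=O
Why: Ozone adds by 1,3-dipolar cycloaddition (Criegee ozonolysis) faster to the more substituted ring alkene than to the isopropenyl group at 1 equiv, opening the ring. The C4 stereocentre is untouched.

**Step 3**
Reactants: 4
Product: 5 ((3R)-6-oxo-3-(prop-1-en-2-yl)heptanoic acid, limononic acid)
Conditions: NaClO2, NaH2PO4, 2-methyl-2-butene, t-BuOH/H2O, rt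
Reagents that add atoms: NaClO2, [Na+].[O-]Cl=O
Why: Pinnick oxidation converts the aldehyde to the acid chemoselectively. The ketone and alkene survive, and the β-stereocentre is not enolisable.

**Step 4**
Reactants: 5, N-hydroxyphthalimide
Product: 6 (N-hydroxyphthalimide ester of 5)
Conditions: DIC, DMAP (cat.), CH2Cl2, rt
Reagents that add atoms: N-hydroxyphthalimide, O=C1c2ccccc2C(=O)N1O
Why: Carbodiimide esterification gives a redox-active ester that is a primary-radical precursor for decarboxylative arylation.

**Step 5**
Reactants: 2, 6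
Product: 7 ((5R)-6-[2,6-bis(methoxymethoxy)-4-methoxyphenyl]-5-(prop-1-en-2-yl)hexan-2-one)
Conditions: 2 (2 equiv), n-BuLi, THF, 0 °C; ZnCl2; then 6, NiCl2·6H2O (10 mol %), 4,4′-di-t-Bu-bipyridine (10 mol %), THF/DMA, rt
Reagents that add atoms: none
Why: Lithiation between the two MOM groups gives ArZnCl. In a Ni-catalysed decarboxylative Negishi coupling it captures the primary radical from the redox-active ester. The stereocentre is β to the radical carbon and keeps its configuration, now as the lavandulyl centre (R).

**Step 6**
Reactants: 7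
Product: 8 ((5R)-6-[2,6-bis(methoxymethoxy)-4-methoxyphenyl]-2-methyl-5-(prop-1-en-2-yl)hexan-2-ol)
Conditions: MeMgBr (1.5 equiv), THF, 0 °C
Reagents that add atoms: MeMgBr, C[Mg]Br
Why: Grignard addition to the methyl ketone gives the tertiary carbinol CMe2OH. The MOM ethers and the isopropenyl group are inert, and no new stereocentre forms.

**Step 7**
Reactants: 9 (4-bromobenzene-1,3-diol)
Product: 10 (4-bromo-1,3-bis(methoxymethoxy)benzene)
Conditions: MOMCl (2.4 equiv), i-Pr2NEt, CH2Cl2, 0 °C → rt
Reagents that add atoms: MOMCl, ClCOC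
Why: Phenol O-alkylation protects both oxygens, giving the B-ring aryl bromide with the 2′,4′-oxygenation pattern already in place.

**Step 8**
Reactants: 11 ((R)-solketal)
Product: 12 ((4S)-2,2-dimethyl-1,3-dioxolane-4-carbaldehyde)
Conditions: Dess–Martin periodinane, NaHCO3, CH2Cl2, 0 °C; crude aldehyde used at once
Reagents that add atoms: none
Why: Mild oxidation of the primary alcohol gives the glyceraldehyde acetonide. The stereocentre is carried over unchanged and becomes C3 of the flavanonol.

**Step 9**
Reactants: 10, 12
Product: 13 ((2,4-bis(methoxymethoxy)phenyl)[(4S)-2,2-dimethyl-1,3-dioxolan-4-yl]methanol, mixture of carbinol epimers)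
Conditions: 10, n-BuLi, THF, –78 °C (Br/Li exchange); then 12, –78 °C
Reagents that add atoms: none
Why: Aryllithium addition to the aldehyde is a 1,2-addition that forms C2 (as a carbinol) next to the fixed C3 centre. The epimers need not be separated because C2 is reset in the last step.

**Step 10**
Reactants: 13
Product: 14 ((2S)-3-aryl-propane-1,2,3-triol, aryl = 2,4-bis(methoxymethoxy)phenyl, C1 epimeric mixture)
Conditions: AcOH/H2O/THF (3:1:1), 30 °C
Reagents that add atoms: water, O
Why: Mild acid hydrolysis of the acetonide; the MOM ethers survive, and the C3 centre is not involved.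

**Step 11**
Reactants: 14
Product: 15 ((2R)-3-aryl-2,3-dihydroxypropanoic acid)
Conditions: TEMPO (20 mol %), PhI(OAc)2 (2.5 equiv), MeCN/H2O 1:1, rt
Reagents that add atoms: water, O
Why: TEMPO/BAIB oxidation of polyols is selective for the primary alcohol and goes to the carboxylic acid. The two secondary alcohols and the stereocentre are untouched.

**Step 12**
Reactants: 15, N,O-dimethylhydroxylamine hydrochloride
Product: 16 (Weinreb amide of 15)
Conditions: EDCI·HCl, HOBt, i-Pr2NEt, CH2Cl2/DMF, 0 °C → rt
Reagents that add atoms: N,O-dimethylhydroxylamine, CNOC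
Why: Carbodiimide coupling forms the N-methoxy-N-methylamide without racemisation, to serve as an acyl donor that stops at the ketone.

**Step 13**
Reactants: 16
Product: 17 ((2R)-2,3-bis(methoxymethoxy)-3-[2,4-bis(methoxymethoxy)phenyl]-N-methoxy-N-methylpropanamide)
Conditions: MOMCl (3 equiv), i-Pr2NEt, TBAI (cat.), CH2Cl2, 0 → 40 °C
Reagents that add atoms: MOMCl, ClCOC
Why: Protecting both secondary alcohols with the same group as the arene oxygens lets one deprotection remove everything later.

**Step 14**
Reactants: 8, 17
Product: 18 (aryl ketone: 2,4,6-trisubstituted aryl carrying the lavandulyl chain and MOM groups, joined to the C2/C3 fragment)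
Conditions: 8, n-BuLi (2.3 equiv), THF, 0 °C; cool to –78 °C, add 17, warm to –40 °C; NH4Cl quench
Reagents that add atoms: none
Why: The first equivalent of base deprotonates the tertiary OH. The second lithiates between OMOM and OMe, and the two such positions are equivalent, so only one regioisomer forms. Addition to the Weinreb amide gives a stable chelated intermediate, so the ketone is released only on workup and C3 does not epimerise.

**Step 15**
Reactants: 18
Product: 19 (target)
Conditions: ZnBr2 (8 equiv), n-PrSH (8 equiv), CH2Cl2, 0 °C → rt; then MeOH, PPTS (cat.), 40 °C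
Reagents that add atoms: none
Why: All six MOM groups are removed. The unmasked 2,4-dihydroxybenzylic alcohol forms an o-quinone methide or benzylic cation that the 8a-OH captures in a 6-membered oxa-cyclisation under thermodynamic control. The 2,3-trans isomer is favoured, so C3 (R, from solketal) sets C2 (R).

---

**Compound list**

1 | 5-methoxybenzene-1,3-diol | COc1cc(O)cc(O)c1 | starting material
2 | 1,3-bis(methoxymethoxy)-5-methoxybenzene | COCOc1cc(OC)cc(OCOC)c1 | intermediate
3 | (R)-(+)-limonene | CC1=CC[C@@H](CC1)C(C)=C | starting material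
4 | (3R)-6-oxo-3-(prop-1-en-2-yl)heptanal | CC(=O)CC[C@H](CC=O)C(C)=C | intermediate
5 | (3R)-6-oxo-3-(prop-1-en-2-yl)heptanoic acid | CC(=O)CC[C@H](CC(=O)O)C(C)=C | intermediate
6 | N-hydroxyphthalimide ester of 5 | CC(=O)CC[C@H](CC(=O)ON1C(=O)c2ccccc2C1=O)C(C)=C | intermediate
7 | (5R)-6-[2,6-bis(methoxymethoxy)-4-methoxyphenyl]-5-(prop-1-en-2-yl)hexan-2-one | CC(=O)CC[C@H](Cc1c(OCOC)cc(OC)cc1OCOC)C(C)=C | intermediate
8 | (5R)-6-[2,6-bis(methoxymethoxy)-4-methoxyphenyl]-2-methyl-5-(prop-1-en-2-yl)hexan-2-ol | CC(C)(O)CC[C@H](Cc1c(OCOC)cc(OC)cc1OCOC)C(C)=C | intermediate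
9 | 4-bromobenzene-1,3-diol | Oc1ccc(Br)c(O)c1 | starting material
10 | 4-bromo-1,3-bis(methoxymethoxy)benzene | COCOc1ccc(Br)c(OCOC)c1 | intermediate
11 | (R)-solketal, [(4R)-2,2-dimethyl-1,3-dioxolan-4-yl]methanol | OC[C@@H]1COC(C)(C)O1 | starting material
12 | (4S)-2,2-dimethyl-1,3-dioxolane-4-carbaldehyde | O=C[C@@H]1COC(C)(C)O1 | intermediate
13 | aryl[(4S)-2,2-dimethyl-1,3-dioxolan-4-yl]methanol, aryl = 2,4-bis(MOMO)phenyl, carbinol epimer mixture | COCOc1ccc(C(O)[C@@H]2COC(C)(C)O2)c(OCOC)c1 | intermediate
14 | (2S)-3-aryl-propane-1,2,3-triol, C1 epimer mixture | COCOc1ccc(C(O)[C@@H](O)CO)c(OCOC)c1 | intermediate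
15 | (2R)-3-aryl-2,3-dihydroxypropanoic acid | COCOc1ccc(C(O)[C@@H](O)C(=O)O)c(OCOC)c1 | intermediate
16 | Weinreb amide of 15 | COCOc1ccc(C(O)[C@@H](O)C(=O)N(C)OC)c(OCOC)c1 | intermediate
17 | bis-MOM Weinreb amide | COCOc1ccc(C(OCOC)[C@@H](OCOC)C(=O)N(C)OC)c(OCOC)c1 | intermediate
18 | hexa-MOM aryl ketone | C=C(C)[C@H](CCC(C)(C)O)Cc1c(OCOC)cc(OC)c(C(=O)[C@H](OCOC)C(OCOC)c2ccc(OCOC)cc2OCOC)c1OCOC | intermediate
19 | (2R,3R)-2-(2,4-dihydroxyphenyl)-3,7-dihydroxy-8-[(2R)-5-hydroxy-5-methyl-2-(prop-1-en-2-yl)hexyl]-5-methoxychroman-4-one | C=C(C)[C@H](CCC(C)(C)O)Cc1c(O)cc(OC)c2c1O[C@H](c1ccc(O)cc1O)[C@@H](O)C2=O | target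

**Total steps:** 15
**Longest linear sequence:** 8 (Steps 8 → 15, starting from solketal)

**Three steps most likely to fail**
1. **Step 15 (deprotection and cyclisation).** The trans selectivity could be low, and the isopropenyl group or tertiary alcohol could react under Lewis acid or thiol. Fallback: separate the C2 diol epimers after Step 14 and close the ring by a kinetic intramolecular Mitsunobu cyclodehydration (DIAD/PPh3) on the separated carbinol, so C2 is set by inversion rather than by equilibrium.
2. **Step 5 (Ni-catalysed decarboxylative coupling of a hindered 2,6-dioxygenated arylzinc).** Fallback: reverse the polarity. Iodinate 2 at C2 (lithiation then I2), make the primary alkyl iodide from 5 by decarboxylative iodination, and couple as alkylzinc with aryl iodide under Pd-PEPPSI Negishi conditions.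
3. **Step 14 (hindered aryllithium adding to the α,β-bis(OMOM) Weinreb amide).** Fallback: reduce 17 to the aldehyde with DIBAL, add the same aryllithium to give the diastereomeric carbinols, and oxidise with Dess–Martin periodinane to the same ketone 18.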